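**Plan**

- Retrosynthetic cuts: the two ester C–O bonds (C6, C10); then C6–C7 and C8–C9 of the seven-membered ring with re-closure of C6–C9; then C4–C5, C1–CH3 and C1–C2.
- Enabling feature: the C6 and C10 oxygens flank the C5–C1 ring fusion and are bridged on the far side by C7–C8–C9, with the one-carbon branch on C8. Without C7 and C8 the core is a cis-bicyclo[3.3.0]octane-2,4-dione (ring A = C1, C5, C6, C9, C10), whose enol can take up allene and open to the seven-membered ring.
- Forward order: an enantiopure cyclopentenone (future C1, C5, C6, C9, C10) receives the C2–C4 chain and the C1 methyl by two cuprate additions. Ring B (C1–C5) closes by a Lewis-acid aldol-type cyclisation. Ring A is then enlarged photochemically from five to seven atoms, and the esters come last.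
- Stereochemistry: the C10 silyloxy group of the starting enone steers methyl anti (C1) and is later oxidised away. The cis ring fusion forces the C4/C5 epoxide onto the α face (C4, C5). A hydroxyl-directed hydride sets C6, and a CBS reduction sets C10.

Key step: step 10

Remark: target numbering C1–C10 is used for all bicyclic compounds (the dione CH2 is C9), α is the face of the C1 methyl and C5 hydrogen, dione 14 is assumed to react as its enol, and (S)-4-(tert-butyldimethylsilyloxy)cyclopent-2-enone is assumed to be purchasable.

**Route**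

Step 1
Reactants: 1 4-methylpent-1-en-3-one
Product: 3 2-(2-bromoethyl)-2-isopropyl-1,3-dioxolane, via β-bromo ketone 2 (not isolated)
Conditions: HBr (g), CH2Cl2, 0 °C; then HOCH2CH2OH, TsOH·H2O (cat.), 4 Å MS, 25 °C
Reagents that add atoms: hydrogen bromide, Br; ethylene glycol, OCCO
Why: Conjugate hydrobromination of the enone followed by acid-catalysed ketalisation is the standard entry to β-halo ketal homoenolate equivalents; no stereocentre is formed.

Step 2
Reactants: 3 2-(2-bromoethyl)-2-isopropyl-1,3-dioxolane; 4 (S)-4-(tert-butyldimethylsilyloxy)cyclopent-2-en-1-one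
Product: 6 (3S,4S)-4-(tert-butyldimethylsilyloxy)-3-[2-(2-isopropyl-1,3-dioxolan-2-yl)ethyl]-1-(trimethylsilyloxy)cyclopent-1-ene, via Grignard reagent 5 (not isolated)
Conditions: Mg, THF, 25 °C; then 4, CuBr·SMe2 (10 mol %), TMSCl, THF, −78 °C; Et3N/pentane work-up
Reagents that add atoms: chlorotrimethylsilane, C[Si](C)(C)Cl
Why: Copper-catalysed, TMSCl-accelerated conjugate addition of the Grignard reagent should occur anti to the silyloxy group, as in prostaglandin-type additions, and the enolate is trapped as the silyl enol ether (the new centre is planarised again in step 3).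

Step 3
Reactants: 6 silyl enol ether
Product: 7 (S)-4-(tert-butyldimethylsilyloxy)-3-[2-(2-isopropyl-1,3-dioxolan-2-yl)ethyl]cyclopent-2-en-1-one
Conditions: Pd(OAc)2 (1.05 equiv), MeCN, 25 °C
Reagents that add atoms: none
Why: Saegusa–Ito oxidation: the divalent palladium enolate formed from the silyl enol ether undergoes β-hydride elimination toward the chain-bearing carbon, returning an enone that now carries the chain on its β-carbon, with the silyloxy stereocentre untouched.

Step 4
Reactants: 7 enone
Product: 8 (3R,4S)-4-(tert-butyldimethylsilyloxy)-3-[2-(2-isopropyl-1,3-dioxolan-2-yl)ethyl]-3-methyl-1-(trimethylsilyloxy)cyclopent-1-ene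
Conditions: Me2CuLi (from MeLi, CuI), TMSCl, THF, −78 → −40 °C; Et3N work-up
Reagents that add atoms: lithium dimethylcuprate, [Li+].C[Cu-]C; chlorotrimethylsilane, C[Si](C)(C)Cl
Why: TMSCl-accelerated Gilman conjugate addition should deliver methyl to the face opposite the adjacent C10 silyloxy group, setting quaternary C1 (methyl trans to OTBS), and it leaves the enolate as the regiodefined C5=C6 silyl enol ether without equilibration that could expel the β-silyloxy group.

Step 5
Reactants: 8 silyl enol ether
Product: 10 10β-(tert-butyldimethylsilyloxy)-4-isopropyl-1α-methylbicyclo[3.3.0]oct-4-en-6-one, via hydroxyethyl ether 9 (not isolated)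
Conditions: TiCl4, CH2Cl2, −78 → −20 °C; aq. NaHCO3
Reagents that add atoms: none
Why: Intramolecular Mukaiyama-type addition of the silyl enol ether carbon C5 to the oxocarbenium ion opened from the dioxolane (C4) closes ring B (5-exo), and the tertiary β-alkoxy ketone then loses ethylene glycol under the Lewis acid to give the conjugated tetrasubstituted enone; no enolate toward C9 is formed, so the C10 silyloxy group should survive.

Step 6
Reactants: 10 bicyclic enone
Product: 11 4α,5α-epoxy-10β-(tert-butyldimethylsilyloxy)-4β-isopropyl-1α-methyl-cis-bicyclo[3.3.0]octan-6-one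
Conditions: DMDO, acetone/CH2Cl2, 0 → 25 °C
Reagents that add atoms: dimethyldioxirane, CC1(C)OO1
Why: Neutral dioxirane epoxidation of the electron-rich tetrasubstituted enone double bond; because C5 is a ring-fusion atom, the new C5–O bond must be cis to the C1 methyl (cis-bicyclo[3.3.0]octane), so oxygen arrives on the convex α face and C4 gets its oxygen α and its isopropyl β.

Step 7
Reactants: 11 epoxy ketone
Product: 12 10β-(tert-butyldimethylsilyloxy)-4α-hydroxy-4β-isopropyl-1α-methyl-cis-bicyclo[3.3.0]octan-6-one (5α-H)
Conditions: SmI2 (2.5 equiv), THF/MeOH, −78 °C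
Reagents that add atoms: none
Why: Samarium diiodide reduction of the α,β-epoxy ketone cleaves the C5–O bond to a samarium enolate that is protonated at C5 on the only face compatible with a cis ring fusion, leaving the tertiary C4 alcohol with retained α configuration.

Step 8
Reactants: 12 silyl ether
Product: 13 4α,10β-dihydroxy-4β-isopropyl-1α-methyl-cis-bicyclo[3.3.0]octan-6-one
Conditions: HF (48 % aq.), MeCN, 0 → 25 °C
Reagents that add atoms: none
Why: Acidic fluoride desilylation frees the C10 alcohol without exposing either β-oxygenated ketone to base.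

Step 9
Reactants: 13 diol
Product: 14 4α-hydroxy-4β-isopropyl-1α-methyl-cis-bicyclo[3.3.0]octane-6,10-dione (5α-H; enolised)
Conditions: Dess–Martin periodinane (1.2 equiv), CH2Cl2, 25 °C
Reagents that add atoms: none
Why: Dess–Martin oxidation of the secondary β-hydroxy ketone should give the cyclic 1,3-dione while the tertiary C4 alcohol is inert; the C10 stereocentre, having controlled C1, is erased here.

Step 10
Reactants: 14 bicyclic 1,3-dione; 15 propadiene
Product: 17 4α-hydroxy-4β-isopropyl-1α-methyl-8-methylene-cis-bicyclo[5.3.0]decane-6,10-dione (5α-H), via cyclobutanol photoadduct 16 (not isolated)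
Conditions: allene (excess, condensed), hν (medium-pressure Hg lamp, Vycor filter), CH2Cl2, −60 °C; then 25 °C
Reagents that add atoms: none
Why: The enolised dione is a 3-hydroxycyclopentenone whose triplet state adds allene stepwise: the dione CH (C9) bonds to the central allene carbon (C8) to give a 1,4-diradical that is allylic on one side and oxygen-stabilised at the enol carbon (C6), and radical recombination then forms C6–C7 and closes the four-membered ring of methylenecyclobutanol 16 (a formal [2+2]). The cyclobutanol is a strained β-hydroxy ketone with respect to C10=O and should open spontaneously by retro-aldol cleavage of C6–C9, the bond shared by the four- and five-membered rings, so ring A grows from five to seven atoms by fragmentation and C8 ends as an exocyclic methylene between two CH2 groups. The closest known reaction is the de Mayo reaction of cyclic 1,3-dione enols with alkenes, combined with the head-to-head orientation that allene shows toward cyclic enones. No stereocentre is created in 17: C1, C4 and C5 pass through unchanged and the two transient centres of 16 (C6, C9) vanish on fragmentation, so the face of attack does not matter. The one selectivity needed is regiochemical (C8 to C9, not to C6); it is secured by the allyl/α-oxy stabilised diradical and by the fact that either enol tautomer leads to the same product. Irradiating through Vycor, where the strongly absorbing enol takes up nearly all the light, and stopping short of full conversion should protect the weakly absorbing β,γ-unsaturated diketone from secondary photoreactions.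

Step 11
Reactants: 17 methylene dione
Product: 18 4α,6β-dihydroxy-4β-isopropyl-1α-methyl-8-methylene-cis-bicyclo[5.3.0]decan-10-one
Conditions: Me4NBH(OAc)3, MeCN/AcOH (1:1), −30 → 0 °C
Reagents that add atoms: none
Why: Evans–Saksena directed reduction: exchange of the tertiary C4 hydroxyl onto boron activates only the β-hydroxy ketone (C6) and delivers hydride intramolecularly to its α face, which is also the convex face, so the 6β-alcohol should form while the C10 ketone, lacking a β-hydroxyl, is left alone.

Step 12
Reactants: 18 β,γ-unsaturated ketone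
Product: 19 4α,6β-dihydroxy-cis-dauc-8-en-10-one (4β-isopropyl, 1α-methyl, 8-methyl)
Conditions: DBU (0.5 equiv), CH2Cl2, 25 °C
Reagents that add atoms: none
Why: Base-mediated isomerisation through the C9 dienolate moves the double bond into conjugation with C10=O (C8=C9, C8 now bearing methyl), the only carbonyl left, and no β-leaving group is present at this stage.

Step 13
Reactants: 20 4-hydroxybenzoic acid
Product: 22 4-(tert-butyldimethylsilyloxy)benzoic acid, via bis-silyl compound 21 (not isolated)
Conditions: TBSCl (2.3 equiv), imidazole, DMF, 25 °C; then AcOH/THF/H2O, 25 °C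
Reagents that add atoms: tert-butyldimethylsilyl chloride, CC(C)(C)[Si](C)(C)Cl
Why: Exhaustive silylation followed by selective hydrolysis of the much more labile silyl ester is the routine way to the phenol-protected acid.

Step 14
Reactants: 22 4-(tert-butyldimethylsilyloxy)benzoic acid
Product: 23 4-(tert-butyldimethylsilyloxy)benzoyl chloride
Conditions: (COCl)2, DMF (cat.), CH2Cl2, 0 → 25 °C
Reagents that add atoms: oxalyl chloride, O=C(Cl)C(=O)Cl
Why: Standard acid chloride formation through the catalytic chloroiminium species; the aryl silyl ether should tolerate the short exposure to HCl in CH2Cl2.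

Step 15
Reactants: 19 diol enone; 23 4-(tert-butyldimethylsilyloxy)benzoyl chloride
Product: 24 6β-[4-(tert-butyldimethylsilyloxy)benzoyloxy]-4α-hydroxy-cis-dauc-8-en-10-one
Conditions: Et3N, DMAP (0.3 equiv), CH2Cl2, 0 → 25 °C
Reagents that add atoms: none
Why: DMAP-catalysed acylation should select the secondary C6 alcohol over the hindered tertiary C4 alcohol and proceeds with retention at C6.

Step 16
Reactants: 24 enone ester
Product: 25 6β-[4-(tert-butyldimethylsilyloxy)benzoyloxy]-cis-dauc-8-ene-4α,10α-diol
Conditions: (S)-Me-CBS oxazaborolidine (C18H20BNO, 0.3 equiv), catecholborane, toluene, −78 → −40 °C; MeOH, pH 7 buffer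
Reagents that add atoms: none
Why: Corey–Bakshi–Shibata reduction: with quaternary C1 as the large flank and vinylic C9 as the small one, the (S)-catalyst should deliver hydride 1,2 to the β face of the enone carbonyl, giving the 10α (10R) allylic alcohol under reagent control; the aryl ester and silyl ether are inert at this temperature.

Step 17
Reactants: 25 allylic alcohol; 26 3-methylbutanoyl chloride
Product: 27 6β-[4-(tert-butyldimethylsilyloxy)benzoyloxy]-10α-(3-methylbutanoyloxy)-cis-dauc-8-en-4α-ol
Conditions: pyridine, DMAP (0.2 equiv), CH2Cl2, 0 → 25 °C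
Reagents that add atoms: none
Why: DMAP-catalysed O-acylation of the secondary allylic alcohol proceeds with retention, and the tertiary C4 alcohol stays free.

Step 18
Reactants: 27 silyl-protected diester
Product: 28 (3S,3aS,4R,8R,8aR)-3-hydroxy-6,8a-dimethyl-8-[(3-methylbutanoyl)oxy]-3-(propan-2-yl)-1,2,3,3a,4,5,8,8a-octahydroazulen-4-yl 4-hydroxybenzoate (CNP0086724.1)
Conditions: TBAF, AcOH (1:1), THF, 0 °C
Reagents that add atoms: none
Why: Buffered fluoride cleaves the aryl silyl ether selectively, and the acetic acid keeps the liberated phenoxide from attacking either ester.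

**Compound list**

1 | 4-methylpent-1-en-3-one | CC(C)C(=O)C=C | starting material
2 | 1-bromo-4-methylpentan-3-one | CC(C)C(=O)CCBr | intermediate
3 | 2-(2-bromoethyl)-2-isopropyl-1,3-dioxolane | CC(C)C1(CCBr)OCCO1 | intermediate
4 | (S)-4-(tert-butyldimethylsilyloxy)cyclopent-2-en-1-one | O=C1C=C[C@@H](O[Si](C)(C)C(C)(C)C)C1 | starting material
5 | [2-(2-isopropyl-1,3-dioxolan-2-yl)ethyl]magnesium bromide | CC(C)C1(CC[Mg]Br)OCCO1 | intermediate
6 | (3S,4S)-4-(tert-butyldimethylsilyloxy)-3-[2-(2-isopropyl-1,3-dioxolan-2-yl)ethyl]-1-(trimethylsilyloxy)cyclopent-1-ene (3,4-trans) | C[Si](C)(C)OC1=C[C@H](CCC2(C(C)C)OCCO2)[C@@H](O[Si](C)(C)C(C)(C)C)C1 | intermediate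
7 | (S)-4-(tert-butyldimethylsilyloxy)-3-[2-(2-isopropyl-1,3-dioxolan-2-yl)ethyl]cyclopent-2-en-1-one | O=C1C=C(CCC2(C(C)C)OCCO2)[C@@H](O[Si](C)(C)C(C)(C)C)C1 | intermediate
8 | (3R,4S)-4-(tert-butyldimethylsilyloxy)-3-[2-(2-isopropyl-1,3-dioxolan-2-yl)ethyl]-3-methyl-1-(trimethylsilyloxy)cyclopent-1-ene (methyl trans to OTBS) | C[Si](C)(C)OC1=C[C@@](C)(CCC2(C(C)C)OCCO2)[C@@H](O[Si](C)(C)C(C)(C)C)C1 | intermediate
9 | 4-(2-hydroxyethoxy)-10β-(tert-butyldimethylsilyloxy)-4-isopropyl-1α-methyl-cis-bicyclo[3.3.0]octan-6-one (titanium-bound; C4 configuration immaterial, drawn with the ether β) | O=C1C[C@H](O[Si](C)(C)C(C)(C)C)[C@]2(C)CC[C@@](OCCO)(C(C)C)[C@H]12 | intermediate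
10 | 10β-(tert-butyldimethylsilyloxy)-4-isopropyl-1α-methylbicyclo[3.3.0]oct-4-en-6-one | O=C1C[C@H](O[Si](C)(C)C(C)(C)C)[C@]2(C)CCC(C(C)C)=C12 | intermediate
11 | 4α,5α-epoxy-10β-(tert-butyldimethylsilyloxy)-4β-isopropyl-1α-methyl-cis-bicyclo[3.3.0]octan-6-one | O=C1C[C@H](O[Si](C)(C)C(C)(C)C)[C@]2(C)CC[C@@]3(C(C)C)O[C@@]123 | intermediate
12 | 10β-(tert-butyldimethylsilyloxy)-4α-hydroxy-4β-isopropyl-1α-methyl-cis-bicyclo[3.3.0]octan-6-one | O=C1C[C@H](O[Si](C)(C)C(C)(C)C)[C@]2(C)CC[C@](O)(C(C)C)[C@H]12 | intermediate
13 | 4α,10β-dihydroxy-4β-isopropyl-1α-methyl-cis-bicyclo[3.3.0]octan-6-one | O=C1C[C@H](O)[C@]2(C)CC[C@](O)(C(C)C)[C@H]12 | intermediate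
14 | 4α-hydroxy-4β-isopropyl-1α-methyl-cis-bicyclo[3.3.0]octane-6,10-dione | O=C1CC(=O)[C@]2(C)CC[C@](O)(C(C)C)[C@H]12 | intermediate
15 | propadiene (allene) | C=C=C | starting material
16 | methylenecyclobutanol photoadduct (cyclobutane C6–C7–C8–C9 fused to ring A on the α face, C6–OH, C8=CH2, C10 ketone) | C=C1C[C@@]2(O)[C@@H]1C(=O)[C@]1(C)CC[C@](O)(C(C)C)[C@@H]12 | intermediate
17 | 4α-hydroxy-4β-isopropyl-1α-methyl-8-methylene-cis-bicyclo[5.3.0]decane-6,10-dione | C=C1CC(=O)[C@]2(C)CC[C@](O)(C(C)C)[C@@H]2C(=O)C1 | intermediate
18 | 4α,6β-dihydroxy-4β-isopropyl-1α-methyl-8-methylene-cis-bicyclo[5.3.0]decan-10-one | C=C1CC(=O)[C@]2(C)CC[C@](O)(C(C)C)[C@@H]2[C@H](O)C1 | intermediate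
19 | 4α,6β-dihydroxy-cis-dauc-8-en-10-one | CC1=CC(=O)[C@]2(C)CC[C@](O)(C(C)C)[C@@H]2[C@H](O)C1 | intermediate
20 | 4-hydroxybenzoic acid | O=C(O)c1ccc(O)cc1 | starting material
21 | tert-butyldimethylsilyl 4-(tert-butyldimethylsilyloxy)benzoate | CC(C)(C)[Si](C)(C)OC(=O)c1ccc(O[Si](C)(C)C(C)(C)C)cc1 | intermediate
22 | 4-(tert-butyldimethylsilyloxy)benzoic acid | O=C(O)c1ccc(O[Si](C)(C)C(C)(C)C)cc1 | intermediate
23 | 4-(tert-butyldimethylsilyloxy)benzoyl chloride | O=C(Cl)c1ccc(O[Si](C)(C)C(C)(C)C)cc1 | intermediate
24 | 6β-[4-(tert-butyldimethylsilyloxy)benzoyloxy]-4α-hydroxy-cis-dauc-8-en-10-one | CC1=CC(=O)[C@]2(C)CC[C@](O)(C(C)C)[C@@H]2[C@H](OC(=O)c2ccc(O[Si](C)(C)C(C)(C)C)cc2)C1 | intermediate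
25 | 6β-[4-(tert-butyldimethylsilyloxy)benzoyloxy]-cis-dauc-8-ene-4α,10α-diol | CC1=C[C@@H](O)[C@]2(C)CC[C@](O)(C(C)C)[C@@H]2[C@H](OC(=O)c2ccc(O[Si](C)(C)C(C)(C)C)cc2)C1 | intermediate
26 | 3-methylbutanoyl chloride | CC(C)CC(=O)Cl | starting material
27 | 6β-[4-(tert-butyldimethylsilyloxy)benzoyloxy]-10α-(3-methylbutanoyloxy)-cis-dauc-8-en-4α-ol | CC1=C[C@@H](OC(=O)CC(C)C)[C@]2(C)CC[C@](O)(C(C)C)[C@@H]2[C@H](OC(=O)c2ccc(O[Si](C)(C)C(C)(C)C)cc2)C1 | intermediate
28 | (3S,3aS,4R,8R,8aR)-3-hydroxy-6,8a-dimethyl-8-[(3-methylbutanoyl)oxy]-3-(propan-2-yl)-1,2,3,3a,4,5,8,8a-octahydroazulen-4-yl 4-hydroxybenzoate | CC1=C[C@@H](OC(=O)CC(C)C)[C@]2(C)CC[C@](O)(C(C)C)[C@@H]2[C@H](OC(=O)c2ccc(O)cc2)C1 | target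

**Step count**

Total: 18 steps. Longest linear sequence: 16 steps (steps 1–12 and 15–18, from compound 1); the aroyl branch (steps 13–14) joins at step 15.

**Steps most likely to fail**

Step 10. The enol may be excited inefficiently while the β,γ-unsaturated diketone product undergoes secondary photoreactions, and part of the allene may add head-to-tail, so that fragmentation in the same flask gives a mixture that is hard to separate. The fallback separates cycloaddition from ring opening while keeping the same bonds. Setting out from 14, O-silylation (TBSCl, Et3N, CH2Cl2) would give the 6-(tert-butyldimethylsilyloxy)-4α-hydroxy-4β-isopropyl-1α-methyl-cis-bicyclo[3.3.0]oct-6-en-10-one F1 (its 10-silyloxy regioisomer converges). Irradiation with allene would give the cyclobutyl silyl ether F2, a stable compound that can be freed of regioisomers by chromatography. HF·pyridine in THF would then unmask the cyclobutanol, which fragments by retro-aldol to 17, where the route resumes.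

Step 5. The enol ether may be protodesilylated without C–C bond formation, or the Lewis acid may strip the C10 silyl ether and trigger dehydration. The fallback sets out from 8: PPTS in wet acetone would hydrolyse both the enol ether and the ketal to the diketone (3R,4S)-4-(tert-butyldimethylsilyloxy)-3-methyl-3-(4-methyl-3-oxopentyl)cyclopentan-1-one F3. Cyclodehydration under enamine and weak-acid catalysis (pyrrolidine, AcOH, toluene, 60 °C) would then give 10, where the route is rejoined. These conditions avoid the alkoxide bases that would expel the β-silyloxy group by E1cB.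

Step 16. Facial selectivity may be poor because the catalyst has to override any substrate preference for hydride attack from the convex α face. The fallback accepts substrate control and inverts afterwards. Setting out from 24, Luche reduction (NaBH4, CeCl3·7H2O, MeOH, −78 °C) should give mainly the 10β-alcohol, the 10-epimer of 25, F4. Mitsunobu esterification with 3-methylbutanoic acid (PPh3, DIAD, toluene) would then install the isovalerate with inversion and return to the route at 27.

Further compounds
F1 | step 10 | 6-(tert-butyldimethylsilyloxy)-4α-hydroxy-4β-isopropyl-1α-methyl-cis-bicyclo[3.3.0]oct-6-en-10-one | O=C1C=C(O[Si](C)(C)C(C)(C)C)[C@H]2[C@@](O)(C(C)C)CC[C@@]12C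
F2 | step 10 | cyclobutyl silyl ether (6-O-tert-butyldimethylsilyl derivative of photoadduct 16) | C=C1C[C@@]2(O[Si](C)(C)C(C)(C)C)[C@@H]1C(=O)[C@]1(C)CC[C@](O)(C(C)C)[C@@H]12
F3 | step 5 | (3R,4S)-4-(tert-butyldimethylsilyloxy)-3-methyl-3-(4-methyl-3-oxopentyl)cyclopentan-1-one | O=C1C[C@@](C)(CCC(=O)C(C)C)[C@@H](O[Si](C)(C)C(C)(C)C)C1
F4 | step 16 | 6β-[4-(tert-butyldimethylsilyloxy)benzoyloxy]-cis-dauc-8-ene-4α,10β-diol (10-epimer of 25) | CC1=C[C@H](O)[C@]2(C)CC[C@](O)(C(C)C)[C@@H]2[C@H](OC(=O)c2ccc(O[Si](C)(C)C(C)(C)C)cc2)C1
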